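The route rests on cutting the depside at two bonds of ring A: the ester C–O bond between the ring A C1 carbonyl and the ring B C4 oxygen, and the ring A C1–C6 bond. The key step forms both in one pot: an acylketene, released by heat from a chlorinated diketo-dioxinone, acylates the free C4–OH of benzyl olivetolate, and the tethered 4-chloro-3,5,7-trioxodecanoyl chain then folds by aldol condensation into ring A. It exploits the polyketide pattern of ring A (oxygen at C2 and C4, Cl at C3 between them, propyl at C6), so chlorine is placed before the arene exists. The precursor is 6-(1-chloro-2,4-dioxoheptyl)-2,2-dimethyl-1,3-dioxin-4-one.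

Key step: step 6

Remark: ring A is the chlorinated ring (C1 carries the ester carbonyl, C2 OH, C3 Cl, C4 OMe, C6 propyl) and ring B the pentyl-bearing salicylic acid ring (C1 CO2H, C2 OH, C4 O-acyl, C6 pentyl); the chain of the decanoate is numbered from its ester carbon; every CHCl centre on the way is racemic and vanishes on aromatisation, so the target has no stereocentre.

Step 1
Reactants: 1 dioxinone [2,2,6-trimethyl-4H-1,3-dioxin-4-one]; 2 acetyl chloride
Product: 3 keto-dioxinone [2,2-dimethyl-6-(2-oxopropyl)-4H-1,3-dioxin-4-one]
Conditions: LiN(SiMe3)2, THF, −78 °C; then 2 (0.5 equiv relative to the dienolate), −78 °C; aq. NH4Cl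
Reagents that add atoms: none
Why: C-acylation of the lithium dienolate of 1 at its γ-carbon (vinylogous Claisen-type acylation), a known preparation of this compound, in which the second equivalent of dienolate absorbs the more acidic product and so prevents double acylation.

Step 2
Reactants: 3 keto-dioxinone
Product: 4 chloro keto-dioxinone [6-(1-chloro-2-oxopropyl)-2,2-dimethyl-4H-1,3-dioxin-4-one; racemic]
Conditions: SO2Cl2 (1.0 equiv), CH2Cl2, 0 °C
Reagents that add atoms: sulfuryl chloride, ClS(Cl)(=O)=O
Why: Electrophilic α-chlorination of an active methylene through its enol, the reaction that turns acetoacetates into 2-chloroacetoacetates: the CH2 between the ketone and the vinylogous ester carbon is the only doubly activated position, the monochloride enolises less readily than 3 so the reaction should stop after one chlorine, and the new CHCl centre forms as a racemate that is erased later.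

Step 3
Reactants: 4 chloro keto-dioxinone; 5 N-methoxy-N-methylbutanamide
Product: 7 chloro diketo-dioxinone [6-(1-chloro-2,4-dioxoheptyl)-2,2-dimethyl-4H-1,3-dioxin-4-one; racemic], via dilithium hemiaminal adduct 6 (not isolated)
Conditions: LiN(iPr)2 (2.1 equiv, commercial solution), THF, −78 °C; then 5, −78 → −40 °C; cold aq. HCl (pH 3); used promptly
Reagents that add atoms: none
Why: Acylation of a 1,3-dianion at its terminal carbon by an N-methoxy-N-methylamide (Weinreb-type ketone synthesis), the standard way from 6-(2-oxoalkyl)dioxinones to diketo-dioxinones: the first equivalent of base removes the CHCl proton and the second the methyl proton, the chlorine then sits on an sp2 enolate carbon (as in the known dianions of 2-chloro-3-oxo esters) and cannot be displaced, and the chelated adduct 6 releases the second ketone only on acidic work-up, so no over-acylation is expected.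

Step 4
Reactants: 8 olivetol [5-pentylbenzene-1,3-diol]
Product: 9 olivetolic acid [2,4-dihydroxy-6-pentylbenzoic acid]
Conditions: MeOMgOCO2Me (2 M in DMF), 120 °C; then aq. HCl, 0 °C
Reagents that add atoms: magnesium methyl carbonate, COC(=O)O[Mg]OC
Why: Kolbe–Schmitt-type ortho-carboxylation through a magnesium phenoxide chelate, a known conversion of olivetol, in which CO2 is delivered ortho to one hydroxyl and para to the other and the chelate shields the β-resorcylic acid from decarboxylation until the cold acidic work-up.

Step 5
Reactants: 9 olivetolic acid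
Product: 10 benzyl olivetolate [benzyl 2,4-dihydroxy-6-pentylbenzoate]
Conditions: BnBr (1.05 equiv), KHCO3, DMF, rt
Reagents that add atoms: benzyl bromide, BrCc1ccccc1
Why: SN2 O-alkylation of the carboxylate, in which hydrogen carbonate deprotonates only the acid so that both phenols stay free, and room temperature avoids decarboxylation.

Step 6
Reactants: 7 chloro diketo-dioxinone; 10 benzyl olivetolate
Product: 14 benzyl 4-[(3-chloro-2,4-dihydroxy-6-propylbenzoyl)oxy]-2-hydroxy-6-pentylbenzoate, via acylketene 11 (not isolated), via aryl triketo ester 12 (not isolated), via aldol adduct 13 (not isolated)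
Conditions: 7 added slowly to 10 (1.5 equiv), PhMe, 110 °C, acetone swept out with N2; then CH2Cl2, Et3N, 0 °C; then HCl (4 M in dioxane), 0 °C → rt
Reagents that add atoms: none
Why: Proposed new method: heating 7 should cause a retro-[4+2] loss of acetone to acylketene 11, which the unchelated ring B C4–OH of 10 captures to give the aryl β-keto ester 12, so the hindered depside C–O bond forms without any attack on a di-ortho-substituted benzoyl carbon; triethylamine then enolises chain C2 of 12, which adds to the C7 ketone to give 13, and acid-promoted dehydration and tautomerisation should deliver ring A with Cl already at C3. The closest known reaction type is the thermolysis of diketo-dioxinones with capture of the acylketene by an alcohol and base-then-acid aromatisation to resorcylate esters, together with the acetoacetylation of phenols by dioxinones; the pairing of a phenol with a chlorine-bearing chain has no direct counterpart. Ring A closes by a 6-(enolendo)-exo-trig aldol condensation (chain C2 to C7, that is ring A C1–C6). No stereocentre is created, since the CHCl centre of 7 and the centres of 13 are lost on aromatisation. Site selectivity between the two phenols of 10 rests on the hydrogen bond of its C2–OH to the benzyl ester carbonyl, which leaves only the C4–OH nucleophilic. Aldol closure must win over Claisen closure and over lactonisation to a pyranone, both of which expel the aryloxide; the C7 ketone is the only carbonyl that is neither an ester nor part of the chlorine-stabilised C3–C5 enolate, and the weak amine base, the low temperature and the excess of 10 during capture support this course.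

Step 7
Reactants: 14 benzyl 4-[(3-chloro-2,4-dihydroxy-6-propylbenzoyl)oxy]-2-hydroxy-6-pentylbenzoate
Product: 15 benzyl 4-[(3-chloro-2-hydroxy-4-methoxy-6-propylbenzoyl)oxy]-2-hydroxy-6-pentylbenzoate
Conditions: MeI (1.1 equiv), K2CO3 (1.0 equiv), acetone, rt
Reagents that add atoms: iodomethane, CI
Why: Williamson ether synthesis under pKa control: the ring A C4–OH (para to the ester carbonyl, next to chlorine, not hydrogen-bonded) is the most acidic and most accessible of the three phenols, whereas the ring A C2–OH and the ring B C2–OH are each locked in a hydrogen bond to an ester carbonyl, so one equivalent of base should give the mono-ether.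

Step 8
Reactants: 15 benzyl 4-[(3-chloro-2-hydroxy-4-methoxy-6-propylbenzoyl)oxy]-2-hydroxy-6-pentylbenzoate
Product: 16 4-[(3-chloro-2-hydroxy-4-methoxy-6-propylbenzoyl)oxy]-2-hydroxy-6-pentylbenzoic acid (target)
Conditions: H2 (1 atm), Pd/C (10% palladium on carbon), EtOAc, rt, stopped at full conversion; no heating on work-up
Reagents that add atoms: none
Why: Hydrogenolysis of the benzylic C–O bond of the ester, which under neutral, base-free conditions at 1 atm should be much faster than reduction of the C–Cl bond of the electron-rich ring A, while the aryl ester and the methyl ether are inert and the acid is isolated cold to avoid decarboxylation.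

Compound list
1 | 2,2,6-trimethyl-4H-1,3-dioxin-4-one | CC1=CC(=O)OC(C)(C)O1 | starting material
2 | acetyl chloride | CC(Cl)=O | starting material
3 | 2,2-dimethyl-6-(2-oxopropyl)-4H-1,3-dioxin-4-one | CC(=O)CC1=CC(=O)OC(C)(C)O1 | intermediate
4 | 6-(1-chloro-2-oxopropyl)-2,2-dimethyl-4H-1,3-dioxin-4-one (racemic) | CC(=O)C(Cl)C1=CC(=O)OC(C)(C)O1 | intermediate
5 | N-methoxy-N-methylbutanamide | CCCC(=O)N(C)OC | starting material
6 | dilithium 1-chloro-1-(2,2-dimethyl-4-oxo-4H-1,3-dioxin-6-yl)-4-[methoxy(methyl)amino]hept-1-ene-2,4-bis(olate) (racemic, enolate geometry undefined) | [Li+].[Li+].CCCC([O-])(N(C)OC)CC([O-])=C(Cl)C1=CC(=O)OC(C)(C)O1 | intermediate (not isolated)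
7 | 6-(1-chloro-2,4-dioxoheptyl)-2,2-dimethyl-4H-1,3-dioxin-4-one (racemic, drawn as the keto tautomer) | CCCC(=O)CC(=O)C(Cl)C1=CC(=O)OC(C)(C)O1 | intermediate
8 | olivetol (5-pentylbenzene-1,3-diol) | CCCCCc1cc(O)cc(O)c1 | starting material
9 | olivetolic acid (2,4-dihydroxy-6-pentylbenzoic acid) | CCCCCc1cc(O)cc(O)c1C(=O)O | intermediate
10 | benzyl 2,4-dihydroxy-6-pentylbenzoate | CCCCCc1cc(O)cc(O)c1C(=O)OCc1ccccc1 | intermediate
11 | 4-chlorodec-1-ene-1,3,5,7-tetraone (acylketene, racemic) | CCCC(=O)CC(=O)C(Cl)C(=O)C=C=O | intermediate (not isolated)
12 | benzyl 4-[(4-chloro-3,5,7-trioxodecanoyl)oxy]-2-hydroxy-6-pentylbenzoate (racemic) | CCCCCc1cc(OC(=O)CC(=O)C(Cl)C(=O)CC(=O)CCC)cc(O)c1C(=O)OCc1ccccc1 | intermediate (not isolated)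
13 | benzyl 4-[(3-chloro-6-hydroxy-2,4-dioxo-6-propylcyclohexane-1-carbonyl)oxy]-2-hydroxy-6-pentylbenzoate (mixture of diastereomers) | CCCCCc1cc(OC(=O)C2C(=O)C(Cl)C(=O)CC2(O)CCC)cc(O)c1C(=O)OCc1ccccc1 | intermediate (not isolated)
14 | benzyl 4-[(3-chloro-2,4-dihydroxy-6-propylbenzoyl)oxy]-2-hydroxy-6-pentylbenzoate | CCCCCc1cc(OC(=O)c2c(CCC)cc(O)c(Cl)c2O)cc(O)c1C(=O)OCc1ccccc1 | intermediate
15 | benzyl 4-[(3-chloro-2-hydroxy-4-methoxy-6-propylbenzoyl)oxy]-2-hydroxy-6-pentylbenzoate | CCCCCc1cc(OC(=O)c2c(CCC)cc(OC)c(Cl)c2O)cc(O)c1C(=O)OCc1ccccc1 | intermediate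
16 | 4-[(3-chloro-2-hydroxy-4-methoxy-6-propylbenzoyl)oxy]-2-hydroxy-6-pentylbenzoic acid (no stereocentre) | CCCCCc1cc(OC(=O)c2c(CCC)cc(OC)c(Cl)c2O)cc(O)c1C(=O)O | target

Total step count: 8
Longest linear sequence: 6 steps (steps 1, 2, 3, 6, 7, 8); the ring B branch (steps 4, 5) joins at step 6.

Steps most likely to fail

1. Step 6. The acylketene may cyclise onto its own enol oxygen to a pyranone faster than the phenol adds. After capture, the chain may close by Claisen condensation or lactonise with loss of the aryloxide instead of closing by aldol. Once base is present, phenoxide may also displace the activated chloride. The fallback uses known chemistry, completes ring A before the depside bond is made, and sets out from 7. Triethylamine in CH2Cl2 should close the ring by the same aldol condensation on the intact dioxinone, giving 8-chloro-7-hydroxy-2,2-dimethyl-5-propyl-4H-1,3-benzodioxin-4-one F1. MeI and K2CO3 in acetone should methylate its only hydroxyl to give 8-chloro-7-methoxy-2,2-dimethyl-5-propyl-4H-1,3-benzodioxin-4-one F2. KOH in aqueous DMSO at 80 °C, followed by cold acidification, should open the acetonide to 3-chloro-2-hydroxy-4-methoxy-6-propylbenzoic acid F3. Trifluoroacetic anhydride in toluene at room temperature should convert F3 into 3-chloro-2-hydroxy-4-methoxy-6-propylbenzoic trifluoroacetic anhydride F4, which acylates the unchelated C4–OH of 10 (the classical depside esterification). The route is rejoined at 15, and step 7 is no longer needed.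

2. Step 3. The chlorinated dianion may not form cleanly (attack of the amide base at chlorine or at the ring carbonyl), or may be acylated so slowly that 4 is returned. The fallback builds the chain before chlorine is present and sets out from 3. Its dianion (LiN(iPr)2, 2 equiv, THF, −78 °C) is added to butanal to give 6-(4-hydroxy-2-oxoheptyl)-2,2-dimethyl-4H-1,3-dioxin-4-one F5, in which the carbinol serves as a latent ketone. N-chlorosuccinimide with catalytic Mg(ClO4)2 in EtOAc should then chlorinate the only doubly activated methylene to give 6-(1-chloro-4-hydroxy-2-oxoheptyl)-2,2-dimethyl-4H-1,3-dioxin-4-one F6. Oxidation of the carbinol with Dess–Martin periodinane in CH2Cl2 rejoins the route at 7.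

3. Step 2. Chlorination may go to the ring C5 position of the dioxinone, or a second chlorine may enter, instead of clean monochlorination of the side-chain methylene. The fallback installs chlorine before the acetyl group and sets out from 1. LiN(iPr)2 and then C2Cl6 in THF at −78 °C should give 6-(chloromethyl)-2,2-dimethyl-4H-1,3-dioxin-4-one F7. Its lithium dienolate (LiN(SiMe3)2, THF, −78 °C) is C-acetylated with 2, which rejoins the route at 4.

Further compounds
F1 | step 6 | 8-chloro-7-hydroxy-2,2-dimethyl-5-propyl-4H-1,3-benzodioxin-4-one | CCCc1cc(O)c(Cl)c2OC(C)(C)OC(=O)c12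
F2 | step 6 | 8-chloro-7-methoxy-2,2-dimethyl-5-propyl-4H-1,3-benzodioxin-4-one | CCCc1cc(OC)c(Cl)c2OC(C)(C)OC(=O)c12
F3 | step 6 | 3-chloro-2-hydroxy-4-methoxy-6-propylbenzoic acid | CCCc1cc(OC)c(Cl)c(O)c1C(=O)O
F4 | step 6 | 3-chloro-2-hydroxy-4-methoxy-6-propylbenzoic trifluoroacetic anhydride | CCCc1cc(OC)c(Cl)c(O)c1C(=O)OC(=O)C(F)(F)F
F5 | step 3 | 6-(4-hydroxy-2-oxoheptyl)-2,2-dimethyl-4H-1,3-dioxin-4-one (racemic) | CCCC(O)CC(=O)CC1=CC(=O)OC(C)(C)O1
F6 | step 3 | 6-(1-chloro-4-hydroxy-2-oxoheptyl)-2,2-dimethyl-4H-1,3-dioxin-4-one (mixture of diastereomers) | CCCC(O)CC(=O)C(Cl)C1=CC(=O)OC(C)(C)O1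
F7 | step 2 | 6-(chloromethyl)-2,2-dimethyl-4H-1,3-dioxin-4-one | ClCC1=CC(=O)OC(C)(C)O1
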